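## Retrosynthetic overview

1. The target is a benzene ring that carries an oxirane para to a CH2O-pentanoyl group and ortho to an O-isobutyryl group. The oxirane's fully substituted carbon Cq is the only stereocentre (S) and also bears a CH2OAc arm. The three esters go on last (acetate, pentanoate, isobutyrate) over a silyl/allyl-protected core.
2. The strategy rests on the O–CH2–Cq unit of the acetoxymethyl arm. Its oxygen is 1,3 to Cq, so a CO2 carbon placed on it reaches Cq through a five-membered 1,3-dioxolan-2-one. Oxirane ⇐ 4-aryl-4-(iodomethyl)-1,3-dioxolan-2-one (ring O on Cq becomes the oxirane O, CH2I the oxirane CH2, ring OCH2 the arm).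
3. Dioxolanone ⇐ 2-arylprop-2-en-1-ol + CO2 + N-iodosuccinimide under a chiral bis(amidine) acid–base catalyst; this sets Cq.
4. 2-Arylallyl alcohol ⇐ Suzuki–Miyaura coupling of an aryl pinacol boronate with 2-bromoprop-2-en-1-ol. Boronate ⇐ bromine–lithium exchange on the O-allyl, O-silyl derivative of methyl 4-bromo-3-hydroxybenzoate.
5. Ring order: dioxolanone ring first (step 6), then the oxirane ring (step 7) with loss of the carbonate carbon.

Key step: step 6

Assumption (remark on the chemistry): the sense of induction of the bis(amidine) catalyst on an allylic alcohol cannot be predicted with certainty. The route is written with whichever antipode delivers the (4R)-carbonate; one calibration run settles the choice.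

## Route

Step 1
Reactants: 1 methyl 4-bromo-3-hydroxybenzoate; 2 allyl bromide
Product: 3 methyl 4-bromo-3-(prop-2-en-1-yloxy)benzoate
Conditions: K2CO3, DMF, rt
Reagents that add atoms: allyl bromide, C=CCBr
Why: Williamson ether synthesis, in which the phenoxide formed with K2CO3 is alkylated by the allylic bromide and the methyl ester is left alone.

Step 2
Reactants: 3 methyl 4-bromo-3-(prop-2-en-1-yloxy)benzoate
Product: 4 [4-bromo-3-(prop-2-en-1-yloxy)phenyl]methanol
Conditions: i-Bu2AlH (2.5 equiv), CH2Cl2, −78 → 0 °C; aq. KNaC4H4O6 work-up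
Reagents that add atoms: none
Why: Hydride reduction of the benzoate ester to the benzylic alcohol with i-Bu2AlH, to which the aryl bromide and the allyl ether are inert at low temperature.

Step 3
Reactants: 4 [4-bromo-3-(prop-2-en-1-yloxy)phenyl]methanol; 5 tert-butyl(chloro)dimethylsilane
Product: 6 {[4-bromo-3-(prop-2-en-1-yloxy)phenyl]methoxy}(tert-butyl)dimethylsilane
Conditions: imidazole, DMF, rt
Reagents that add atoms: tert-butyl(chloro)dimethylsilane, CC(C)(C)[Si](C)(C)Cl
Why: Imidazole-promoted silylation of a primary alcohol, giving a silyl ether that withstands the organolithium, the Suzuki base and the later K2CO3/MeOH.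

Step 4
Reactants: 6 {[4-bromo-3-(prop-2-en-1-yloxy)phenyl]methoxy}(tert-butyl)dimethylsilane; 7 2-isopropoxy-4,4,5,5-tetramethyl-1,3,2-dioxaborolane
Product: 9 tert-butyl(dimethyl){[3-(prop-2-en-1-yloxy)-4-(4,4,5,5-tetramethyl-1,3,2-dioxaborolan-2-yl)phenyl]methoxy}silane, via aryllithium 8 (not isolated)
Conditions: n-BuLi (1.1 equiv), THF, −78 °C; then 7, −78 °C → rt; aq. NH4Cl
Reagents that add atoms: 2-isopropoxy-4,4,5,5-tetramethyl-1,3,2-dioxaborolane, CC(C)OB1OC(C)(C)C(C)(C)O1 (n-butyllithium, [Li]CCCC, supplies the lithium of intermediate 8 only)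
Why: Bromine–lithium exchange followed by electrophilic borylation is used instead of a palladium-catalysed borylation, because an aryl–palladium bromide ortho to the O-allyl group would cyclise by Heck carbopalladation, whereas the ortho-oxygen-stabilised aryllithium is trapped by the borate at −78 °C before it can touch the allyl group.

Step 5
Reactants: 9 tert-butyl(dimethyl){[3-(prop-2-en-1-yloxy)-4-(4,4,5,5-tetramethyl-1,3,2-dioxaborolan-2-yl)phenyl]methoxy}silane; 10 2-bromoprop-2-en-1-ol
Product: 11 2-[4-({[tert-butyl(dimethyl)silyl]oxy}methyl)-2-(prop-2-en-1-yloxy)phenyl]prop-2-en-1-ol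
Conditions: Pd(dppf)Cl2 (5 mol%), K2CO3, 1,4-dioxane/H2O, 60 °C
Reagents that add atoms: 2-bromoprop-2-en-1-ol, OCC(Br)=C
Why: Suzuki–Miyaura coupling in which oxidative addition occurs at the vinyl bromide, so the aryl group reaches palladium only by transmetalation and leaves at once by reductive elimination, which spares the O-allyl group and tolerates the free hydroxyl.

Step 6
Reactants: 11 2-[4-({[tert-butyl(dimethyl)silyl]oxy}methyl)-2-(prop-2-en-1-yloxy)phenyl]prop-2-en-1-ol; 12 carbon dioxide; 13 N-iodosuccinimide
Product: 15 (4R)-4-[4-({[tert-butyl(dimethyl)silyl]oxy}methyl)-2-(prop-2-en-1-yloxy)phenyl]-4-(iodomethyl)-1,3-dioxolan-2-one, via hemicarbonate 14 (not isolated)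
Conditions: CO2 (1 atm), N-iodosuccinimide (1.2 equiv), C2-symmetric N,N'-bis[4-(pyrrolidin-1-yl)quinolin-2-yl]-1,2-diphenylethane-1,2-diamine·HNTf2 (1:1 salt, 10 mol%) in the antipode that leads to (4R)-15, 4 Å molecular sieves, toluene, −20 °C, dark; aq. Na2S2O3 work-up
Reagents that add atoms: carbon dioxide, O=C=O; N-iodosuccinimide, O=C1CCC(=O)N1I
Why: Proposed new method: the primary hydroxyl of 11 is expected to add reversibly to CO2 at the free amidine of the catalyst, giving hemicarbonate 14 as a hydrogen-bonded amidinium carbonate, while the protonated amidine activates N-iodosuccinimide and hands iodonium to the terminal CH2 of the aryl-substituted alkene; a carbonate oxygen then attacks Cq anti to iodine. The closest known reaction types are the bis(amidine)-catalysed enantioselective iodocarbonation of homoallylic alcohols with CO2, which closes six-membered carbonates, and enantioselective halocyclisations of 2-arylallyl amides that close five-membered rings; the shorter allylic tether used here has not been shown. The single new ring, the 1,3-dioxolan-2-one, closes in the 5-exo-trig mode (oxygen on the internal alkene carbon Cq, CH2I left outside the ring), the normal mode for the hemicarbonate of an allylic alcohol. The stereocentre Cq is set by the catalyst alone, which holds the carbonate and the iodine donor in one chiral ion-paired assembly and so decides which face of the prochiral alkene receives iodine and, anti to it, oxygen. The step needs Markovnikov regioselectivity, secured by the aryl ring with its ortho oxygen that stabilises positive charge at Cq, and chemoselectivity over the O-allyl alkene and the electron-rich ring, secured by the higher nucleophilicity of the 1,1-disubstituted styrene-type alkene, by its being the only alkene within reach of the tethered carbonate, and by the buffered acid, toluene and low temperature. Facial selectivity is the open point, because the electron-rich aryl group may loosen the iodonium towards a planar benzylic cation.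

Step 7
Reactants: 15 (4R)-4-[4-({[tert-butyl(dimethyl)silyl]oxy}methyl)-2-(prop-2-en-1-yloxy)phenyl]-4-(iodomethyl)-1,3-dioxolan-2-one
Product: 17 {(2R)-2-[4-({[tert-butyl(dimethyl)silyl]oxy}methyl)-2-(prop-2-en-1-yloxy)phenyl]oxiran-2-yl}methanol, via iodo diol 16 (not isolated)
Conditions: K2CO3 (3 equiv), MeOH, 0 °C → rt; neutral work-up, Et3N-deactivated silica
Reagents that add atoms: none
Why: Methoxide transesterifies the cyclic carbonate (the CO2 carbon leaves as dimethyl carbonate) and the freed tertiary alkoxide displaces the neighbouring primary iodide in a 3-exo-tet Williamson closure, so the Cq–O bond made in step 6 is kept, the configuration at Cq is retained, and a Payne shift of the product, which is degenerate for this skeleton, cannot erode it.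

Step 8
Reactants: 17 {(2R)-2-[4-({[tert-butyl(dimethyl)silyl]oxy}methyl)-2-(prop-2-en-1-yloxy)phenyl]oxiran-2-yl}methanol; 18 acetic anhydride
Product: 19 {(2S)-2-[4-({[tert-butyl(dimethyl)silyl]oxy}methyl)-2-(prop-2-en-1-yloxy)phenyl]oxiran-2-yl}methyl acetate
Conditions: Ac2O, pyridine, 4-(dimethylamino)pyridine (cat.), CH2Cl2, 0 °C
Reagents that add atoms: acetic anhydride, CC(=O)OC(C)=O
Why: Nucleophile-catalysed acylation of the primary alcohol under basic conditions that leave the acid-sensitive oxirane intact (the descriptor changes from R to S only because the priority of the arm changes).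

Step 9
Reactants: 19 {(2S)-2-[4-({[tert-butyl(dimethyl)silyl]oxy}methyl)-2-(prop-2-en-1-yloxy)phenyl]oxiran-2-yl}methyl acetate
Product: 20 {(2S)-2-[4-(hydroxymethyl)-2-(prop-2-en-1-yloxy)phenyl]oxiran-2-yl}methyl acetate
Conditions: Bu4NF (1.2 equiv), AcOH (1.2 equiv), THF, 0 °C → rt
Reagents that add atoms: none
Why: Fluoride-mediated desilylation of the primary silyl ether, buffered with acetic acid so that no free alkoxide attacks the acetate or the oxirane.

Step 10
Reactants: 20 {(2S)-2-[4-(hydroxymethyl)-2-(prop-2-en-1-yloxy)phenyl]oxiran-2-yl}methyl acetate; 21 pentanoic anhydride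
Product: 22 {4-[(2S)-2-(acetoxymethyl)oxiran-2-yl]-3-(prop-2-en-1-yloxy)phenyl}methyl pentanoate
Conditions: pentanoic anhydride, Et3N, 4-(dimethylamino)pyridine (cat.), CH2Cl2, 0 °C
Reagents that add atoms: pentanoic anhydride, CCCCC(=O)OC(=O)CCCC
Why: Nucleophile-catalysed acylation of the benzylic alcohol with the anhydride, chosen over the acid chloride so that no chloride or HCl able to open the oxirane is formed.

Step 11
Reactants: 22 {4-[(2S)-2-(acetoxymethyl)oxiran-2-yl]-3-(prop-2-en-1-yloxy)phenyl}methyl pentanoate; 23 2-methylpropanoic anhydride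
Product: 25 {4-[(2S)-2-(acetoxymethyl)oxiran-2-yl]-3-[(2-methylpropanoyl)oxy]phenyl}methyl pentanoate, via stannyl aryloxide 24 (not isolated)
Conditions: Pd(PPh3)4 (5 mol%), 2-methylpropanoic anhydride (3 equiv), Bu3SnH (1.2 equiv, added slowly), CH2Cl2, rt; aq. KF work-up
Reagents that add atoms: 2-methylpropanoic anhydride, CC(C)C(=O)OC(=O)C(C)C (tributyltin hydride, CCCC[SnH](CCCC)CCCC, supplies the tin of intermediate 24 only)
Why: Palladium-catalysed hydrostannolysis of the allyl aryl ether (π-allyl formation, hydride transfer from tin, loss of propene) gives the tributylstannyl aryloxide, which the anhydride already present acylates as it forms, so that a free phenoxide ortho to the oxirane, which could open it through an ortho-quinone methide, never builds up.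

## Compound list

1 | methyl 4-bromo-3-hydroxybenzoate | COC(=O)c1ccc(Br)c(O)c1 | starting material
2 | allyl bromide (3-bromoprop-1-ene) | C=CCBr | starting material
3 | methyl 4-bromo-3-(prop-2-en-1-yloxy)benzoate | COC(=O)c1ccc(Br)c(OCC=C)c1 | intermediate
4 | [4-bromo-3-(prop-2-en-1-yloxy)phenyl]methanol | OCc1ccc(Br)c(OCC=C)c1 | intermediate
5 | tert-butyl(chloro)dimethylsilane | CC(C)(C)[Si](C)(C)Cl | starting material
6 | {[4-bromo-3-(prop-2-en-1-yloxy)phenyl]methoxy}(tert-butyl)dimethylsilane | CC(C)(C)[Si](C)(C)OCc1ccc(Br)c(OCC=C)c1 | intermediate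
7 | 2-isopropoxy-4,4,5,5-tetramethyl-1,3,2-dioxaborolane | CC(C)OB1OC(C)(C)C(C)(C)O1 | starting material
8 | [4-({[tert-butyl(dimethyl)silyl]oxy}methyl)-2-(prop-2-en-1-yloxy)phenyl]lithium | CC(C)(C)[Si](C)(C)OCc1ccc([Li])c(OCC=C)c1 | intermediate
9 | tert-butyl(dimethyl){[3-(prop-2-en-1-yloxy)-4-(4,4,5,5-tetramethyl-1,3,2-dioxaborolan-2-yl)phenyl]methoxy}silane | CC(C)(C)[Si](C)(C)OCc1ccc(B2OC(C)(C)C(C)(C)O2)c(OCC=C)c1 | intermediate
10 | 2-bromoprop-2-en-1-ol | OCC(Br)=C | starting material
11 | 2-[4-({[tert-butyl(dimethyl)silyl]oxy}methyl)-2-(prop-2-en-1-yloxy)phenyl]prop-2-en-1-ol | CC(C)(C)[Si](C)(C)OCc1ccc(C(=C)CO)c(OCC=C)c1 | intermediate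
12 | carbon dioxide | O=C=O | starting material
13 | N-iodosuccinimide | O=C1CCC(=O)N1I | starting material
14 | 2-[4-({[tert-butyl(dimethyl)silyl]oxy}methyl)-2-(prop-2-en-1-yloxy)phenyl]prop-2-en-1-yl hydrogen carbonate (held as its amidinium salt) | CC(C)(C)[Si](C)(C)OCc1ccc(C(=C)COC(=O)O)c(OCC=C)c1 | intermediate
15 | (4R)-4-[4-({[tert-butyl(dimethyl)silyl]oxy}methyl)-2-(prop-2-en-1-yloxy)phenyl]-4-(iodomethyl)-1,3-dioxolan-2-one | CC(C)(C)[Si](C)(C)OCc1ccc([C@@](O2)(COC2=O)CI)c(OCC=C)c1 | intermediate
16 | (2R)-2-[4-({[tert-butyl(dimethyl)silyl]oxy}methyl)-2-(prop-2-en-1-yloxy)phenyl]-3-iodopropane-1,2-diol | CC(C)(C)[Si](C)(C)OCc1ccc([C@@](O)(CO)CI)c(OCC=C)c1 | intermediate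
17 | {(2R)-2-[4-({[tert-butyl(dimethyl)silyl]oxy}methyl)-2-(prop-2-en-1-yloxy)phenyl]oxiran-2-yl}methanol | CC(C)(C)[Si](C)(C)OCc1ccc([C@@]2(CO)CO2)c(OCC=C)c1 | intermediate
18 | acetic anhydride | CC(=O)OC(C)=O | starting material
19 | {(2S)-2-[4-({[tert-butyl(dimethyl)silyl]oxy}methyl)-2-(prop-2-en-1-yloxy)phenyl]oxiran-2-yl}methyl acetate | CC(C)(C)[Si](C)(C)OCc1ccc([C@@]2(COC(C)=O)CO2)c(OCC=C)c1 | intermediate
20 | {(2S)-2-[4-(hydroxymethyl)-2-(prop-2-en-1-yloxy)phenyl]oxiran-2-yl}methyl acetate | OCc1ccc([C@@]2(COC(C)=O)CO2)c(OCC=C)c1 | intermediate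
21 | pentanoic anhydride | CCCCC(=O)OC(=O)CCCC | starting material
22 | {4-[(2S)-2-(acetoxymethyl)oxiran-2-yl]-3-(prop-2-en-1-yloxy)phenyl}methyl pentanoate | CCCCC(=O)OCc1ccc([C@@]2(COC(C)=O)CO2)c(OCC=C)c1 | intermediate
23 | 2-methylpropanoic anhydride | CC(C)C(=O)OC(=O)C(C)C | starting material
24 | {4-[(2S)-2-(acetoxymethyl)oxiran-2-yl]-3-[(tributylstannyl)oxy]phenyl}methyl pentanoate | CCCCC(=O)OCc1ccc([C@@]2(COC(C)=O)CO2)c(O[Sn](CCCC)(CCCC)CCCC)c1 | intermediate
25 | {4-[(2S)-2-(acetoxymethyl)oxiran-2-yl]-3-[(2-methylpropanoyl)oxy]phenyl}methyl pentanoate | CCCCC(=O)OCc1ccc([C@@]2(COC(C)=O)CO2)c(OC(=O)C(C)C)c1 | target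

## Step count and risk

Total step count: 11. Longest linear sequence: 11 steps (1 → 25).

Steps most likely to fail:

Step 6. Facial selectivity may be poor if the iodonium opens to a planar benzylic cation before the carbonate closes. Conversion may stall because CO2 capture is reversible and closure of the more strained five-membered carbonate is slower than the known six-membered case. N-Iodosuccinimide may also iodinate the alkoxy-substituted ring. The fallback sets out from allylic alcohol 11 and comes back to the route at epoxy alcohol 17, leaving out 15 and step 7. It is a catalytic Katsuki–Sharpless asymmetric epoxidation with Ti(OiPr)4 (10 mol%), D-(−)-diisopropyl tartrate (12 mol%), t-BuOOH and 4 Å molecular sieves in CH2Cl2 at −20 °C. The L-(+)-tartrate gives (S)-configured 2-substituted glycidols from primary allylic alcohols, so the D-(−)-ester should deliver oxygen to the face that gives (R)-17. The isolated O-allyl alkene is not touched because only the titanium-bound allylic alcohol is activated. This fallback makes no compound outside the list (F0).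

Step 11. The metal aryloxide freed next to the oxirane may push the benzylic C–O bond open through an ortho-quinone methide before the anhydride captures it, which would erode the configuration or lead to benzofuran-type rearrangement; turnover of the hydrostannolysis may also be sluggish. The fallback sets out from allylic alcohol 11 and comes back to the route at target 25; in it the oxirane is made only after the aryl ester is in place. Alcohol 11 is alkylated with 4-methoxybenzyl chloride (NaH, DMF) to the 4-methoxybenzyl ether F1. Bu4NF in THF gives benzylic alcohol F2. Pentanoic anhydride with Et3N and 4-(dimethylamino)pyridine gives pentanoate F3. Pd(PPh3)4 with morpholine (Tsuji–Trost allyl transfer, harmless here because no oxirane is present) gives phenol F4. 2-Methylpropanoic anhydride with Et3N and 4-(dimethylamino)pyridine gives aryl 2-methylpropanoate F5. DDQ in wet CH2Cl2 removes the 4-methoxybenzyl group to give allylic alcohol F6. Katsuki–Sharpless epoxidation with Ti(OiPr)4, D-(−)-diisopropyl tartrate and t-BuOOH at −20 °C gives epoxy alcohol F7. Acetylation with 18 and pyridine at 0 °C then gives 25.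

Step 5. Zerovalent palladium may ionise the allyl aryl ether under the basic aqueous conditions, with loss of the allyl group, or the hindered ortho-alkoxy boronate may protodeboronate before transmetalation. The fallback sets out from aryl bromide 6 and comes back to the route at 11, leaving out boronate 9 and all palladium. Aryllithium 8, made as in step 4, is transmetalated with MgBr2·OEt2 to arylmagnesium bromide F8. This is added with CuI (10 mol%) in THF to propargyl alcohol (C#CCO) that has first been converted to its magnesium alkoxide with i-PrMgCl. The reaction is an alkoxide-directed, copper-catalysed carbomagnesiation of the alkyne that places the aryl group on the internal carbon and gives 11 on protonation.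

## Further compounds

F0 | step 6 | none | none
F1 | step 11 | tert-butyl{[4-{3-[(4-methoxybenzyl)oxy]prop-1-en-2-yl}-3-(prop-2-en-1-yloxy)phenyl]methoxy}dimethylsilane | CC(C)(C)[Si](C)(C)OCc1ccc(C(=C)COCc2ccc(OC)cc2)c(OCC=C)c1
F2 | step 11 | [4-{3-[(4-methoxybenzyl)oxy]prop-1-en-2-yl}-3-(prop-2-en-1-yloxy)phenyl]methanol | OCc1ccc(C(=C)COCc2ccc(OC)cc2)c(OCC=C)c1
F3 | step 11 | [4-{3-[(4-methoxybenzyl)oxy]prop-1-en-2-yl}-3-(prop-2-en-1-yloxy)phenyl]methyl pentanoate | CCCCC(=O)OCc1ccc(C(=C)COCc2ccc(OC)cc2)c(OCC=C)c1
F4 | step 11 | [3-hydroxy-4-{3-[(4-methoxybenzyl)oxy]prop-1-en-2-yl}phenyl]methyl pentanoate | CCCCC(=O)OCc1ccc(C(=C)COCc2ccc(OC)cc2)c(O)c1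
F5 | step 11 | [4-{3-[(4-methoxybenzyl)oxy]prop-1-en-2-yl}-3-[(2-methylpropanoyl)oxy]phenyl]methyl pentanoate | CCCCC(=O)OCc1ccc(C(=C)COCc2ccc(OC)cc2)c(OC(=O)C(C)C)c1
F6 | step 11 | [4-(3-hydroxyprop-1-en-2-yl)-3-[(2-methylpropanoyl)oxy]phenyl]methyl pentanoate | CCCCC(=O)OCc1ccc(C(=C)CO)c(OC(=O)C(C)C)c1
F7 | step 11 | {4-[(2R)-2-(hydroxymethyl)oxiran-2-yl]-3-[(2-methylpropanoyl)oxy]phenyl}methyl pentanoate | CCCCC(=O)OCc1ccc([C@@]2(CO)CO2)c(OC(=O)C(C)C)c1
F8 | step 5 | bromo[4-({[tert-butyl(dimethyl)silyl]oxy}methyl)-2-(prop-2-en-1-yloxy)phenyl]magnesium | CC(C)(C)[Si](C)(C)OCc1ccc([Mg]Br)c(OCC=C)c1
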